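## Analysis of the target

The target 15 is an aryl enol ether made of two units. The first is a coumarin (benzene ring A fused to pyranone ring B; atoms O1, C2, C3, C4, C4a, C5–C8, C8a) with a methoxy group on C6 and a free hydroxyl on C7. The second is a benzene ring C, bonded through one oxygen to C3 of ring B. Ring C carries the ether oxygen on C1', a free hydroxyl on C3' and a 3-methoxy-3-oxopropyl chain on C4', para to the ether oxygen. There is no stereocentre, so the problem is one of connectivity and chemoselectivity only.

The sensitive groups are:
- the coumarin lactone, which hydroxide or alkoxide opens;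
- the C3=C4 bond, an enol ether conjugated to the carbonyl, which can be hydrogenated or oxidised;
- the methyl ester;
- the hydroxyl on C3', which sits ortho to the propanoate chain and can close onto the ester to give a dihydrocoumarin with loss of methanol.

The hard part is the C3–O–C1' linkage. C3 is an sp2 carbon next to the lactone carbonyl, where nucleophiles prefer conjugate addition at C4, and ring C is too electron-rich for nucleophilic aromatic substitution. Two phenolic hydroxyls (O7 and O3') must also stay out of the ether-forming step.

The strategy rests on one feature: the ether oxygen on C3 is the enol oxygen of a 3-hydroxycoumarin, a stable and acidic phenol-like enol. The bond from this oxygen to C1' can therefore be made by transfer of an aryl group from boron through copper.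

## Retrosynthetic reasoning

**15 to 14.** The two O–H bonds on O7 and O3' are traced back to benzyl ethers in 14. Benzyl is chosen because it survives every earlier step and can be removed at low temperature by a boron Lewis acid with a cation scavenger. Hydrogenolysis is avoided as the first choice because of the C3=C4 bond. Unmasking last keeps both phenols out of the copper step and keeps the O3' phenol from closing onto the ester during the route.

**14 to 6 and 13.** The bond cut is O–C1', between the enol oxygen and ring C. The other ether bond, C3–O, would need an electrophilic C3; a 3-halocoumarin invites attack at C4, and the ring C partner would then be a resorcinol-type phenol whose two hydroxyls must be told apart. Cutting at C1' leaves the oxygen on the coumarin as the enol 6 and puts boron on ring C in 13, so the site of the new bond is fixed by the carbon that bears boron. The forward reaction must arylate oxygen and not C4 of 6, under conditions mild enough for the lactone and the ester. A copper-mediated oxidative coupling at room temperature with an amine base meets this.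

**6 to 5.** The C3–O bond of the enol is traced to the C3–N bond of the acetamide 5. Hydrolysis of the enamide has to replace nitrogen by oxygen without opening ring B for good and without removing the benzyl group on O7.

**5 to 2 and 3.** Ring B is opened at C3=C4 and at O1–C2. The aldehyde carbon of 2 becomes C4, its ortho hydroxyl becomes O1, and 3 supplies C2, C3 and the nitrogen that masks O3. The forward reaction is a condensation of the aldehyde with the oxazolone 4, formed from 3 in the flask, followed by lactonisation. This builds the complete coumarin before the two halves are joined.

**2 to 1.** The benzyl group on O4 of the aldehyde (the later O7) is removed. The forward step must alkylate O4 and leave O2 free; O2 is hydrogen-bonded to the formyl group and is the less acidic site.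

**13 to 12 to 11.** The C–B bond is traced through the pinacol ester 12 to the C–Br bond of 11. A palladium-catalysed borylation is preferred to halogen–metal exchange because the methyl ester would not tolerate an aryllithium.

**11 to 10 to 8 and 9.** The saturated chain is traced to the cinnamate 10, and its C=C bond is cut to the aldehyde 8 and the ylide 9. The ylide brings the two chain carbons and the methyl ester in one step. The reduction that follows must saturate the alkene and leave the aryl bromide and the benzyl ether alone.

**8 to 7.** The benzyl group on the phenol oxygen is removed, which leads to the bromo aldehyde 7. Bromine in 7 is para to the formyl group, so boron, and later the ether oxygen, end up para to the chain.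

## Alternatives that were turned down

**Alternative 1:** The cut is O1–C8a of ring B. The precursor is the cinnamic acid A2, whose aryl ring has no oxygen on the future C8a and whose α-carbon already carries the ether oxygen to ring C; ring C is held as a dihydrocoumarin. In the key step a flavin photocatalyst under blue light and air turns the acid about its double bond so that the carboxyl faces the arene. It then oxidises the arene, and the carboxylate oxygen bonds to the ring carbon para to methoxy, giving A1. Methanolysis of A1 would open the saturated lactone and remove the acetate to give 15.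
- For: the ether is made early by simple chemistry, the lactone protects both the phenol and the acid of ring C, and the oxygen on C8a comes from a C–H bond. The route is shorter than the chosen one.
- Against: the α-aryloxy acrylic acid is an electron-rich enol ether and is exposed to light, sensitiser and air, so oxidative cleavage of the alkene is a real side path. The method is known for cinnamic acids without an α-heteroatom. The arene carries an acetoxy group, which raises its oxidation potential, and the diaryl-ether-like ring C can be oxidised in competition. Bond formation ortho to methoxy instead of para is also possible.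
- Comparison: Alternative 1 is stronger in step count and in protecting-group economy. The chosen route offers a ground-state coupling at room temperature whose site is fixed by boron and by the single free hydroxyl, and a ring B made by a classical condensation.

**Alternative 2:** The cut is C3–O, with both halves as free phenols: the coumarin A4 and the dihydrocoumarin A5. Anodic oxidation of A4 in the presence of excess A5 would join C3 to the phenol oxygen and give A3. The oxidised form of A4 has spin and charge density on C3, passed on through C4a and the C3=C4 bond as at the β-carbon of a lignol. Loss of the hydrogen on C3 restores the coumarin, and methanolysis of A3 gives 15.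
- For: two steps from cheap phenols, no protecting groups, and the best atom economy of all four strategies.
- Against: the density in oxidised A4 is shared by O7, C8, C6 and C3, and A5 can react through oxygen or through its ortho carbons, so homo-dimers and C–C cross-dimers compete with the wanted C–O product. A3 is still a phenol of similar potential and can be oxidised further. Nothing in either substrate directs the coupling to one site.
- Comparison: Alternative 2 is far shorter. The chosen route assigns each oxygen its role by protection and by the position of boron, so a single constitutional isomer is expected.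

**Alternative 3:** Ring C is cut at C3'–C4' and C5'–C6'. The precursor A7 is a 2-pyranone that carries the coumarin-3-yloxy group on C5 and a pent-4-ynoate ester on O3. On heating, the tethered alkyne adds across C3 and C6 of the pyranone; decarboxylative cycloreversion then gives the benzene ring and the six-membered lactone at once, as in A6. Acidic methanolysis of A6 would remove the acetal and open the lactone to give 15.
- For: the substitution pattern of ring C is set by the tether, the conditions are neutral, and the lactone again protects phenol and acid together.
- Against: the difficult bond is not removed but moved. A7 still needs an ether from coumarin C3 to a 3,5-dioxygenated 2-pyranone, which is harder to reach than 6. The ester tether prefers the conformation that holds the alkyne away from the diene, so high temperature is needed, and the enol ester can transfer its acyl group.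
- Comparison: Alternative 3 is stronger only in that ring C needs no aryl–metal chemistry and no late Lewis-acid deprotection. The chosen route takes ring C from a cheap benzene derivative and spends its risk on one bond.

Key step: step 9

Remark: compounds 1, 3, 7 and 9 are taken to be catalogue compounds; in step 9 copper is used in stoichiometric amount with air present.

## Steps

Step 1
Reactants: 1 2,4-dihydroxy-5-methoxybenzaldehyde
Product: 2 4-(benzyloxy)-2-hydroxy-5-methoxybenzaldehyde
Conditions: BnBr (1.05 equiv), NaHCO3, KI (cat.), MeCN, 70 °C
Reagents that add atoms: benzyl bromide, BrCc1ccccc1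
Why: Williamson etherification; the hydroxyl on C4, para to the formyl group, is the more acidic one and the hydroxyl on C2 is held in a hydrogen bond to the aldehyde, so a weak hydrogencarbonate base with one equivalent of halide should alkylate O4 only.

Step 2
Reactants: 2 4-(benzyloxy)-2-hydroxy-5-methoxybenzaldehyde; 3 N-acetylglycine
Product: 5 N-[7-(benzyloxy)-6-methoxy-2-oxo-2H-chromen-3-yl]acetamide, via 2-methyl-1,3-oxazol-5(4H)-one 4 (not isolated)
Conditions: Ac2O, NaOAc, 110 °C
Reagents that add atoms: none
Why: Erlenmeyer–Plöchl condensation in its Perkin-type coumarin variant; the anhydride cyclodehydrates 3 to the oxazolone 4, whose C4 methylene condenses with the aldehyde, and the ortho phenol oxygen then opens the oxazolone carbonyl, which closes ring B and releases the acetamide; the benzyl and methyl ethers are inert.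

Step 3
Reactants: 5 N-[7-(benzyloxy)-6-methoxy-2-oxo-2H-chromen-3-yl]acetamide
Product: 6 7-(benzyloxy)-3-hydroxy-6-methoxy-2H-chromen-2-one
Conditions: 3 M aq HCl/EtOH (1:1), 80 °C, stopped at full conversion
Reagents that add atoms: water, O
Why: Acid hydrolysis of an enamide; loss of the acetyl group gives the 3-amino compound, whose enamine is hydrolysed through the iminium ion to the α-keto lactone, which rests as the conjugated enol 6; O7 is conjugated to the lactone and poorly basic, so its benzyl ether should survive dilute acid for the short time needed.

Step 4
Reactants: 7 4-bromo-2-hydroxybenzaldehyde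
Product: 8 2-(benzyloxy)-4-bromobenzaldehyde
Conditions: BnBr, K2CO3, DMF, rt
Reagents that add atoms: benzyl bromide, BrCc1ccccc1
Why: Williamson etherification of the only hydroxyl; it removes the acidic proton before the ylide step and prevents the later cinnamate from lactonising.

Step 5
Reactants: 8 2-(benzyloxy)-4-bromobenzaldehyde; 9 methyl (triphenylphosphoranylidene)acetate
Product: 10 methyl (2E)-3-[2-(benzyloxy)-4-bromophenyl]prop-2-enoate
Conditions: toluene, 80 °C
Reagents that add atoms: none
Why: Wittig olefination with a stabilised ylide, which should favour the E-alkene; the geometry is of no consequence because the double bond is saturated in the next step.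

Step 6
Reactants: 10 methyl (2E)-3-[2-(benzyloxy)-4-bromophenyl]prop-2-enoate
Product: 11 methyl 3-[2-(benzyloxy)-4-bromophenyl]propanoate
Conditions: H2 (3 atm), RhCl(PPh3)3 (5 mol %), toluene/EtOH (1:1), 40 °C
Reagents that add atoms: none
Why: Homogeneous hydrogenation with the rhodium chloride phosphine complex saturates the disubstituted conjugated alkene and does not cleave aryl C–Br or benzyl C–O bonds, which a heterogeneous palladium catalyst would attack.

Step 7
Reactants: 11 methyl 3-[2-(benzyloxy)-4-bromophenyl]propanoate
Product: 12 methyl 3-[2-(benzyloxy)-4-(4,4,5,5-tetramethyl-1,3,2-dioxaborolan-2-yl)phenyl]propanoate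
Conditions: B2pin2 (1.2 equiv), PdCl2(dppf) (3 mol %), KOAc (3 equiv), 1,4-dioxane, 85 °C
Reagents that add atoms: bis(pinacolato)diboron, CC1(C)OB(OC1(C)C)B1OC(C)(C)C(C)(C)O1
Why: Miyaura borylation; zerovalent palladium inserts into the C–Br bond, acetate assists the transfer of boron, and the weak base leaves the methyl ester and the benzyl ether untouched.

Step 8
Reactants: 12 methyl 3-[2-(benzyloxy)-4-(4,4,5,5-tetramethyl-1,3,2-dioxaborolan-2-yl)phenyl]propanoate
Product: 13 [3-(benzyloxy)-4-(3-methoxy-3-oxopropyl)phenyl]boronic acid
Conditions: NaIO4 (3 equiv), NH4OAc (3 equiv), acetone/H2O (1:1), rt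
Reagents that add atoms: water, O
Why: Hydrolysis of the pinacol ester is driven to completion because periodate cleaves the released diol; the buffered medium at room temperature leaves the ester and the benzyl ether intact.

Step 9
Reactants: 6 7-(benzyloxy)-3-hydroxy-6-methoxy-2H-chromen-2-one; 13 [3-(benzyloxy)-4-(3-methoxy-3-oxopropyl)phenyl]boronic acid (2 equiv)
Product: 14 methyl 3-[2-(benzyloxy)-4-{[7-(benzyloxy)-6-methoxy-2-oxo-2H-chromen-3-yl]oxy}phenyl]propanoate
Conditions: Cu(OAc)2 (2 equiv), pyridine (5 equiv), 4 Å MS, CH2Cl2, air, rt
Reagents that add atoms: none
Why: This is a Chan–Lam–Evans oxidative C–O coupling, the reaction known for phenols and other acidic O–H partners with arylboronic acids, applied here to the phenol-like enol of ring B. Acetate on divalent copper deprotonates the 3-hydroxyl of 6 and the enolate binds copper through oxygen; the aryl group of 13 is then transferred from boron to copper. A second divalent copper, or oxygen from the air, oxidises this aryl copper enolate to trivalent copper, and reductive elimination joins the enol oxygen to C1' and releases monovalent copper, which air returns to the divalent state. No ring is closed and no stereocentre is formed. The step needs O-arylation and not C4-arylation: the oxygen-bound copper enolate keeps the C3=C4 bond conjugated with ring A and the lactone, whereas a C4-bound form would give up that conjugation, so the aryl group should be delivered to oxygen. It needs reaction at one hydroxyl only, which the benzyl ethers on O7 and O3' secure, and it needs the lactone and the ester to survive, which pyridine at room temperature allows. The site on ring C is fixed by the carbon that carries boron, para to the propanoate chain. Molecular sieves and the excess of 13 offset the loss of boronic acid to oxidation and homocoupling.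

Step 10
Reactants: 14 methyl 3-[2-(benzyloxy)-4-{[7-(benzyloxy)-6-methoxy-2-oxo-2H-chromen-3-yl]oxy}phenyl]propanoate
Product: 15 methyl 3-{2-hydroxy-4-[(7-hydroxy-6-methoxy-2-oxo-2H-chromen-3-yl)oxy]phenyl}propanoate
Conditions: BCl3 (5 equiv), C6HMe5 (6 equiv), CH2Cl2, −78 °C; MeOH quench at −78 °C, then aq NaHCO3
Reagents that add atoms: none
Why: Lewis-acid debenzylation; BCl3 binds the benzyl ether oxygens and the benzyl cations are taken up by pentamethylbenzene in a Friedel–Crafts alkylation; at −78 °C the methyl ether, the methyl ester, the lactone and the enol ether should not react, and the methanol quench frees the phenols from boron and keeps the chain as the open methyl ester.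

## Compound list

1 | 2,4-dihydroxy-5-methoxybenzaldehyde | COc1cc(C=O)c(O)cc1O | starting material
2 | 4-(benzyloxy)-2-hydroxy-5-methoxybenzaldehyde | COc1cc(C=O)c(O)cc1OCc1ccccc1 | intermediate
3 | N-acetylglycine | CC(=O)NCC(=O)O | starting material
4 | 2-methyl-1,3-oxazol-5(4H)-one | CC1=NCC(=O)O1 | intermediate
5 | N-[7-(benzyloxy)-6-methoxy-2-oxo-2H-chromen-3-yl]acetamide | COc1cc2cc(NC(C)=O)c(=O)oc2cc1OCc1ccccc1 | intermediate
6 | 7-(benzyloxy)-3-hydroxy-6-methoxy-2H-chromen-2-one | COc1cc2cc(O)c(=O)oc2cc1OCc1ccccc1 | intermediate
7 | 4-bromo-2-hydroxybenzaldehyde | O=Cc1ccc(Br)cc1O | starting material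
8 | 2-(benzyloxy)-4-bromobenzaldehyde | O=Cc1ccc(Br)cc1OCc1ccccc1 | intermediate
9 | methyl (triphenylphosphoranylidene)acetate | COC(=O)C=P(c1ccccc1)(c1ccccc1)c1ccccc1 | starting material
10 | methyl (2E)-3-[2-(benzyloxy)-4-bromophenyl]prop-2-enoate | COC(=O)/C=C/c1ccc(Br)cc1OCc1ccccc1 | intermediate
11 | methyl 3-[2-(benzyloxy)-4-bromophenyl]propanoate | COC(=O)CCc1ccc(Br)cc1OCc1ccccc1 | intermediate
12 | methyl 3-[2-(benzyloxy)-4-(4,4,5,5-tetramethyl-1,3,2-dioxaborolan-2-yl)phenyl]propanoate | COC(=O)CCc1ccc(B2OC(C)(C)C(C)(C)O2)cc1OCc1ccccc1 | intermediate
13 | [3-(benzyloxy)-4-(3-methoxy-3-oxopropyl)phenyl]boronic acid | COC(=O)CCc1ccc(B(O)O)cc1OCc1ccccc1 | intermediate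
14 | methyl 3-[2-(benzyloxy)-4-{[7-(benzyloxy)-6-methoxy-2-oxo-2H-chromen-3-yl]oxy}phenyl]propanoate | COC(=O)CCc1ccc(Oc2cc3cc(OC)c(OCc4ccccc4)cc3oc2=O)cc1OCc1ccccc1 | intermediate
15 | methyl 3-{2-hydroxy-4-[(7-hydroxy-6-methoxy-2-oxo-2H-chromen-3-yl)oxy]phenyl}propanoate | COC(=O)CCc1ccc(Oc2cc3cc(OC)c(O)cc3oc2=O)cc1O | target

## Step count and risk

Total step count: 10. Longest linear sequence: 7 steps (7 to 8, 10, 11, 12, 13, 14, 15). The coumarin branch from 1 needs 3 steps before the union.

**Step 9 (key step).** Three things may go wrong. Copper may be tied up by chelation between the enolate oxygen and the lactone carbonyl of 6, so that aryl transfer stalls. The electron-rich enol may be oxidised by divalent copper and air, with oxidative dimerisation at C4. The boronic acid may be used up by oxidation and homocoupling before it couples. Fallback, from 13 and 2, returning at 14: the ether is made first at an sp3 carbon and ring B is built around it. Oxidation of 13 with aqueous H2O2 would give methyl 3-[2-(benzyloxy)-4-hydroxyphenyl]propanoate F1. Alkylation with tert-butyl bromoacetate (K2CO3, acetone) would give tert-butyl 2-[3-(benzyloxy)-4-(3-methoxy-3-oxopropyl)phenoxy]acetate F2. CF3CO2H in CH2Cl2 would free 2-[3-(benzyloxy)-4-(3-methoxy-3-oxopropyl)phenoxy]acetic acid F3. Perkin condensation of F3 with the aldehyde 2 (Ac2O, Et3N, 120 °C) would then give 14.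

**Step 3.** Acid-mediated cleavage of the O7 benzyl ether may compete with hydrolysis of the enamide if long heating is needed. Fallback, from 2, returning at 6: Horner–Wadsworth–Emmons olefination of 2 with methyl 2-[(tert-butyldimethylsilyl)oxy]-2-(dimethoxyphosphoryl)acetate (LiN(SiMe3)2, 2.2 equiv, THF, −78 °C to rt) would give methyl 3-[4-(benzyloxy)-2-hydroxy-5-methoxyphenyl]-2-[(tert-butyldimethylsilyl)oxy]prop-2-enoate F4 as an E/Z mixture. Fluoride (Bu4NF, AcOH, THF) would unmask methyl 3-[4-(benzyloxy)-2-hydroxy-5-methoxyphenyl]-2-oxopropanoate F5. F5 should lactonise with catalytic TsOH in toluene at 60 °C to the enol 6, with no strong aqueous acid in the sequence.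

**Step 10.** Demethylation at O6 may occur if boron bound to the neighbouring O7 delivers chloride on warming. The freed O3' phenol may close onto the ester. Ring benzylation may occur if the scavenger is outrun. Fallback, from 14, returning at 15: hydrogenolysis of both benzyl ethers with H2 (1 atm) over palladium on carbon (Pd/C) in EtOAc at room temperature, stopped at uptake of two equivalents, so that the trisubstituted C3=C4 bond, which should be reduced much more slowly, is kept. No new compound is made on this path.

**Step 6.** Hydrogenation of the ortho-substituted conjugated alkene may be slow with the rhodium catalyst, and forcing it may start reductive loss of bromine. Fallback, from 8, returning at 11: three-component reductive alkylation of Meldrum's acid with 8 and Hantzsch ester (L-proline cat., EtOH, rt) would give 5-[2-(benzyloxy)-4-bromobenzyl]-2,2-dimethyl-1,3-dioxane-4,6-dione F6. Heating F6 in MeOH/pyridine would open the ring and decarboxylate to 11, with no hydrogenation and no need for 9.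

**Step 1.** Alkylation may spread to O2 and give over-benzylation. Fallback, from 1, returning at 2: exhaustive benzylation (BnBr, K2CO3, DMF) would give 2,4-bis(benzyloxy)-5-methoxybenzaldehyde F7. MgBr2·OEt2 in toluene/Et2O at reflux would remove only the benzyl group ortho to the formyl group by chelation and give 2.

## Further compounds

F1 | step 9 | methyl 3-[2-(benzyloxy)-4-hydroxyphenyl]propanoate | COC(=O)CCc1ccc(O)cc1OCc1ccccc1
F2 | step 9 | tert-butyl 2-[3-(benzyloxy)-4-(3-methoxy-3-oxopropyl)phenoxy]acetate | COC(=O)CCc1ccc(OCC(=O)OC(C)(C)C)cc1OCc1ccccc1
F3 | step 9 | 2-[3-(benzyloxy)-4-(3-methoxy-3-oxopropyl)phenoxy]acetic acid | COC(=O)CCc1ccc(OCC(=O)O)cc1OCc1ccccc1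
F4 | step 3 | methyl 3-[4-(benzyloxy)-2-hydroxy-5-methoxyphenyl]-2-[(tert-butyldimethylsilyl)oxy]prop-2-enoate (E/Z mixture) | COC(=O)C(O[Si](C)(C)C(C)(C)C)=Cc1cc(OC)c(OCc2ccccc2)cc1O
F5 | step 3 | methyl 3-[4-(benzyloxy)-2-hydroxy-5-methoxyphenyl]-2-oxopropanoate | COC(=O)C(=O)Cc1cc(OC)c(OCc2ccccc2)cc1O
F6 | step 6 | 5-[2-(benzyloxy)-4-bromobenzyl]-2,2-dimethyl-1,3-dioxane-4,6-dione | CC1(C)OC(=O)C(Cc2ccc(Br)cc2OCc2ccccc2)C(=O)O1
F0 | step 10 | none | none
F7 | step 1 | 2,4-bis(benzyloxy)-5-methoxybenzaldehyde | COc1cc(C=O)c(OCc2ccccc2)cc1OCc1ccccc1
A1 | alternative 1 | 7-acetoxy-6-methoxy-3-[(2-oxochroman-7-yl)oxy]coumarin | COc1cc2cc(Oc3ccc4CCC(=O)Oc4c3)c(=O)oc2cc1OC(C)=O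
A2 | alternative 1 | (2Z)-3-(4-acetoxy-3-methoxyphenyl)-2-[(2-oxochroman-7-yl)oxy]prop-2-enoic acid | OC(=O)/C(Oc1ccc2CCC(=O)Oc2c1)=C/c1ccc(OC(C)=O)c(OC)c1
A3 | alternative 2 | 7-hydroxy-6-methoxy-3-[(2-oxochroman-7-yl)oxy]coumarin | COc1cc2cc(Oc3ccc4CCC(=O)Oc4c3)c(=O)oc2cc1O
A4 | alternative 2 | 7-hydroxy-6-methoxycoumarin (scopoletin) | COc1cc2ccc(=O)oc2cc1O
A5 | alternative 2 | 7-hydroxychroman-2-one | O=C1CCc2ccc(O)cc2O1
A6 | alternative 3 | 6-methoxy-7-(methoxymethoxy)-3-[(2-oxochroman-7-yl)oxy]coumarin | COCOc1cc2oc(=O)c(Oc3ccc4CCC(=O)Oc4c3)cc2cc1OC
A7 | alternative 3 | 5-{[6-methoxy-7-(methoxymethoxy)-2-oxo-2H-chromen-3-yl]oxy}-2-oxo-2H-pyran-3-yl pent-4-ynoate | C#CCCC(=O)Oc1cc(Oc2cc3cc(OC)c(OCOC)cc3oc2=O)coc1=O
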